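A reading at 20 h means little until one knows how much of the flask's final target is still to come at that hour, so I reckoned that first.

| setting | elm | alder | red | teal |
|---|---|---|---|---|
| substrate | 0.16 M (fed, over 12 min) | 0.16 M (fed, over 12 min) | 0.16 M (fed, over 12 min) | 0.16 M (fed, over 12 min) |
| partner | 0.090 M | 0.15 M | 0.120 M | 0.168 M |
| capture agent | 0.016 M | 0.016 M | 0.0160 M | 0.0160 M |
| temperature | −5 °C | 12 °C |  |  |
| remark | run made earlier | run made earlier | at 0 °C throughout | at 0 °C until 12 min, from then on at 25 °C |
| time |  |  | 20 h | 20 h |

- elm (time / h: target / %): 1.33: 0; 4.00: 7; 8.00: 8; 10.0: 11; 15.0: 13; 20.0: 15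
- alder (time / h: target / %): 0.833: 18; 1.33: 28; 2.00: 33; 4.00: 45; 6.00: 48; 12.0: 54

(each reading ± 1.5 percentage points)

- a reading or a percentage of target counts all its forms, free or not

- which of the two ends with the higher amount of target, in percent of the substrate charged ("neither" if they lie within 2 percentage points) (red / teal / neither)
- target at the end, in percent of the substrate charged, red
- target at the end, in percent of the substrate charged, teal

I worked with the fraction left and not the fraction made. I assumed that partner stays roughly as charged, so that what has yet to become target falls as in a pseudo-first-order step, whose rate is a rate constant times partner, and the fraction left is exp(−rate × time). Elm's 7% at 4.00 h gave me a rate of 0.0181 h⁻¹, and alder's 28% at 1.33 h gave 0.247 h⁻¹. Both are readings with their scatter. Divided by partner, they differ by a factor of 8.17 between −5 °C and 12 °C, with 2.10 as its logarithm. I laid that logarithm straight against temperature and multiplied by each partner charge. That gave an estimated rate of 0.0449 h⁻¹ for red and, by extrapolation, of 1.38 h⁻¹ for teal.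

For red the fraction left at the reading came to 40.8%, and that number, the share of the final target still to come at the time of reading, is what I carried. Teal's estimated rate times time is 27.6, so its fraction left lay far below red's, and I took teal's reading for a plateau.

The same fraction turns a last reading into a ceiling. Elm's 15% with 69.6% left means 49.3%, and alder's 54% with 5.16% left means 56.9%. A straight line through these against temperature put red's ceiling at 51.5% and teal's at 62.8%. Those rates had taken the whole charge as ceiling, so this reckoning is rough. I committed to 30.5% for red and the higher 62.8% for teal.

The forecast said teal, with 28% for red and 55% for teal, lower than my teal, on the ground that “Loss or reversal at higher temperature may cap it near 55%”.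

Red ended at 32.5% and teal at 65.6%, so teal held more.

    substrate → open intermediate (k = 6.80 × 10⁻⁴ s⁻¹, Ea = 84.0 kJ mol⁻¹)
    open intermediate + capture agent → trapped intermediate (k = 0.00200 M⁻¹ s⁻¹, Ea = 61.0 kJ mol⁻¹)
    crystals ⇌ target, rate k3*(cs3 - [target]) while solid is left; crystals form when [target] > cs3 (solubility = 8.20 mM, k = 0.00710 s⁻¹)
    partner + open intermediate → target (k = 2.80 × 10⁻⁴ M⁻¹ s⁻¹, Ea = 71.0 kJ mol⁻¹)
    2 open intermediate → homo product (k = 2.00 × 10⁻⁴ M⁻¹ s⁻¹, Ea = 49.0 kJ mol⁻¹)
    target ⇌ isomer of the product (K = 1.60, k = 3.70 × 10⁻⁴ s⁻¹, Ea = 92.0 kJ mol⁻¹, ΔH = −41.0 kJ mol⁻¹)
    (constants at 0 °C)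

Left for 200 h, teal stood at 65.6%, while red moved on to 38.8%, so 16.2% of that amount was still to come at red's reading, where I had carried 40.8%. I then put the fraction left to a neighbour, a flask like red kept at −15 °C. The same line gives it a rate of 0.00703 h⁻¹, so 86.9% is left at the reading, and a ceiling of 44.8% then means 5.87% of target. That flask held 8.96% of target, with 38.9% of the substrate charged still open intermediate.

The readings come from a simulation with constants of no real substance; scatter was added.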